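Two constants can be read from the earlier runs, and each flask then follows from one target molecule: how fast it is made, and how long it lasts once made.

| flask | substrate | temperature | remark | time |
|---|---|---|---|---|
| larch | 1.3 M | 2 °C | run made earlier |  |
| ash | 1.3 M | 52 °C | run made earlier |  |
| green | 2.6 M | 70 °C |  | 5.0 min |
| blue | 2.6 M | 10 °C |  | 5.0 min |
| teal | 2.6 M | 40 °C |  | 5.0 min |
| grey | 2.6 M | −20 °C |  | 5.0 min |

| run | time / min | target / % | substrate / % |
|---|---|---|---|
| larch | 12.0 | 2.3 | 97.8 |
| larch | 20.0 | 0.2 | 96.5 |
| larch | 30.0 | 2.5 | 95.4 |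
| larch | 40.0 | 3.9 | 94.0 |
| larch | 60.0 | 5.1 | 90.8 |
| larch | 80.0 | 6.3 | 87.8 |
| larch | 150 | 10.4 | 78.7 |
| ash | 1.00 | 27.6 | 61.2 |
| ash | 1.50 | 36.3 | 50.2 |
| ash | 2.50 | 50.2 | 35.8 |
| ash | 3.00 | 53.3 | 31.0 |
| ash | 5.00 | 63.1 | 20.3 |
| ash | 8.00 | 66.5 | 14.2 |
| ash | 12.0 | 65.7 | 9.7 |

(standard deviation of a reading: 0.5 percentage points)

- a reading or a percentage of target counts all its forms, free or not
- a reading of substrate is of its free form alone

* the flask with the highest amount of target, in percent of the substrate charged ("all alike" if they lie within 1.5 percentage points) (green / blue / teal / grey / all alike)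
* final target, as a percentage of the substrate charged, in green
* final target, as a percentage of the substrate charged, in blue
* final target, as a percentage of the substrate charged, in teal
* final target, as a percentage of the substrate charged, in grey

How much does warming speed the making of target? The ash run gains 0.276 min⁻¹ of the charge by its first reading, and the larch run gains 6.93 × 10⁻⁴ min⁻¹ over its whole length, a factor of 398 between 2 °C and 52 °C. Taken as exponential in degrees, that factor gives 8.63 from the ash run up to green.

How long does target last? Target is the intermediate of a consecutive reaction. Between 8.00 min and 12.0 min the ash run loses 4.5 percentage points of substrate and 0.8 points of target. If each lost substrate became target, the loss of target, divided by c(target), is a first-order constant of 0.0202 min⁻¹, as a reading. Scaled by the same factor, which is a guess, this gives the target lifetime in green, the mean time a target molecule lasts there: 5.75 min.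

Does green make target before losing it? Making takes 0.420 min, short against that lifetime, so the reckoning here lets target decay from the full charge over 5.0 min, leaving 41.9 %. Percentages are carried unchanged from 1.3 M to 2.6 M. The scaled starting rate gives teal 32.8 %, blue 0.903 % and grey 0.0249 %, so green leads.

The forecast also names green, but stands higher for green: 60 % (range 45 % to 75 %), since there “substrate is consumed and target sits near the plateau”. For teal it gives 40 %, for blue 1.7 %, for grey 0.03 %.

The flasks give green 36.2 %, teal 33.0 %, blue 1.26 % and grey 0.0138 %, and green leads.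

    substrate + target ⇌ idle adduct, settled at all times (K = 0.380 M⁻¹, ΔH = −42.0 kJ mol⁻¹)
    isomer of the product A ⇌ isomer of the product B (K = 16.0, k = 0.00847 s⁻¹, Ea = 89.0 kJ mol⁻¹, ΔH = −14.0 kJ mol⁻¹)
    substrate ⇌ target (K = 13.1, k = 0.0341 s⁻¹, Ea = 90.0 kJ mol⁻¹, ΔH = 33.0 kJ mol⁻¹)
    target ⇌ isomer of the product A (K = 3.92, k = 7.44 × 10⁻⁴ s⁻¹, Ea = 105 kJ mol⁻¹, ΔH = −14.0 kJ mol⁻¹)
    target → over-reaction product (k = 0.00344 s⁻¹, Ea = 110 kJ mol⁻¹)
    (constants at 70 °C)

Green has not come to rest at 5.00 min: its target has fallen from 59.1 % at 2.50 min to 36.2 %. Ten times the time spans 8.70 of the target lifetimes estimated for green from the ash and larch runs, and green then holds 0.0462 % of target, with over-reaction product up from 49.0 % to 82.9 %. In grey the same scaling gives a lifetime of 2.75 × 10⁵ min, far longer than 50.0 min. Grey's target rises from 0.0138 % to 0.138 %, ten times as much, with over-reaction product at 0 %.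

The runs were generated by integration for substances that don't exist; noise was put on by code.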